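## Retrosynthetic overview

1. Target 36 ⇐ global deprotection of 35 ⇐ Stille coupling of the C2 vinyl triflate 28 with the (2Z,4E)-dienylstannane 34 (from propargyl alcohol by carbomagnesiation–iodination and a distannane linchpin).
2. (Z)-Enal, carried as acetal 24 ⇐ Cr(CO)3-catalysed 1,4-hydrogenation of diene 23 ⇐ Negishi coupling of the kinetic enol triflate of ketone 17 ⇐ hydroboration–oxidation of C9=C10 (sets C10); C6 carbinol ⇐ organocerium addition.
3. Five-membered ring ⇐ one [3+2] step that forms C2–C3 and C1–C5 of the spiro[4.5]decane from spiro-cyclopropyl ketone 7 and the chiral (E)-alkenyl boronate 10 (C1–B later becomes C1–OH); 7 ⇐ cyclohexane-1,3-dione (cyclopropanation, enol triflate, B-alkyl Suzuki coupling).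
4. Enabling feature: in 7 the strained C1–C3/C2–C3 σ-bonds of the three-membered ring lie α to the C4 ketone and allylic to C7=C8, so the ketyl opens to an O–C4=C3–C8=C7 dienolate and a primary CH2 radical. The absolute configuration comes from the (R)-carbinol carbon of 10, which is oxidised away in step 16.
5. Ring order: six-membered ring (purchased) → three-membered ring (step 1) → five-membered ring (step 6, consuming the three-membered ring) → temporary silylene ring (step 9, removed in step 21).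

Key step: step 6

Assumption: radical addition to 10 is taken to follow a Felkin–Anh-type sense; because the (R)-carbinol centre of 10 is fixed, a wrong C2 epimer is a separable diastereomer and cannot erode enantiopurity.

Locants and abbreviations: spiro[4.5]decane intermediates are numbered C1 (CH–B or CH–O), C2 (CH bearing the side chain), C3, C4 (CH2), C5 (spiro carbon), C6 (C=O, later C(CH3)–O), C7, C8 (CH2), C9, C10 (carbon bearing the propyl chain). CIP letters at C2, C5 and C10 change with substituent priorities although no centre is inverted. TBS = tert-butyldimethylsilyl, PMB = 4-methoxybenzyl, Bpin = 4,4,5,5-tetramethyl-1,3,2-dioxaborolan-2-yl, Tf = trifluoromethanesulfonyl.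

## Route

Step 1
Reactants: 1 cyclohexane-1,3-dione
Product: 2 spiro[2.5]octane-4,8-dione
Conditions: (2-bromoethyl)diphenylsulfonium triflate, K2CO3, EtOAc, rt
Reagents that add atoms: (2-bromoethyl)diphenylsulfonium trifluoromethanesulfonate, BrCC[S+](c1ccccc1)c1ccccc1.[O-]S(=O)(=O)C(F)(F)F
Why: Spirocyclopropanation of a 1,3-dione: base converts the salt into a vinylsulfonium ion, the dione enolate adds to it (Michael addition) and the resulting ylide–enolate closes by 3-exo-tet displacement of Ph2S; no stereocentre is formed.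

Step 2
Reactants: 2 spiro[2.5]octane-4,8-dione
Product: 4 8-oxospiro[2.5]oct-4-en-4-yl trifluoromethanesulfonate, via lithium enolate 3 (not isolated)
Conditions: LiN(SiMe3)2 (1.0 equiv), THF, −78 °C; PhNTf2, −78 to 0 °C
Reagents that add atoms: N-phenylbis(trifluoromethanesulfonimide), O=S(=O)(N(c1ccccc1)S(=O)(=O)C(F)(F)F)C(F)(F)F
Why: Enol triflate formation: C3 is quaternary, so the dione enolises only away from it, and one equivalent of base gives a single monoenolate that is O-sulfonylated; no stereocentre.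

Step 3
Reactants: 4 8-oxospiro[2.5]oct-4-en-4-yl trifluoromethanesulfonate; 5 allyl tert-butyldimethylsilyl ether
Product: 7 8-[3-(TBS-oxy)propyl]spiro[2.5]oct-7-en-4-one, via alkylborane 6 (not isolated)
Conditions: 5, 9-BBN, THF, rt; then 4, PdCl2(dppf) (5 mol %), K3PO4, DMF/H2O, rt
Reagents that add atoms: none
Why: B-alkyl Suzuki–Miyaura coupling: anti-Markovnikov hydroboration of 5 followed by sp3–sp2 coupling with the enol triflate under zerovalent palladium catalysis; the C7=C8 bond cannot move into conjugation because C3 is quaternary.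

Step 4
Reactants: 8 (R)-but-3-yn-2-ol
Product: 9 (R)-but-3-yn-2-yl 4-methoxybenzyl ether
Conditions: NaH, PMBCl, Bu4NI (cat.), THF/DMF, 0 °C to rt
Reagents that add atoms: 4-methoxybenzyl chloride, COc1ccc(CCl)cc1
Why: Williamson ether synthesis on the alkoxide; the carbinol stereocentre is not touched.

Step 5
Reactants: 9 (R)-but-3-yn-2-yl 4-methoxybenzyl ether
Product: 10 (R,E)-alkenyl boronate
Conditions: pinacolborane, Cp2Zr(H)Cl (5 mol %), Et3N (10 mol %), neat, 60 °C
Reagents that add atoms: pinacolborane, CC1(C)OBOC1(C)C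
Why: Zirconium-catalysed syn-hydroboration of the terminal alkyne puts boron on the terminal carbon and gives the (E)-alkenyl boronate; the carbinol centre is untouched.

Step 6
Reactants: 7 8-[3-(TBS-oxy)propyl]spiro[2.5]oct-7-en-4-one; 10 (R,E)-alkenyl boronate
Product: 11 (1S,2R,5R)-spirocyclic boronate
Conditions: SmI2 (20 mol %), Sm powder (20 mol %), 10 (3 equiv), THF (0.5 M), 55 °C; chromatographic separation of diastereomers
Reagents that add atoms: none
Why: Proposed new method: SmI2 should reduce the ketone of 7 to a ketyl whose fragmentation cleaves a C3–CH2 bond of the three-membered ring, giving a primary radical and a trivalent-samarium dienolate (O–C4=C3–C8=C7); the radical adds to the boron-free alkene carbon of 10 (new C2–C3 bond), the α-boryl radical closes onto the dienolate α-carbon (new C1–C5 bond), and the new ketyl returns its electron to trivalent samarium so that SmI2 turns over. The closest known reaction type is the SmI2-catalysed formal [3+2] cycloaddition of alkyl cyclopropyl ketones with alkenes and alkynes; a β-substituted alkenyl boronate as partner and a spiro dienolate as radical acceptor are the new elements. The one ring closure is a 5-exo-trig radical cyclisation (7-endo attack at the γ-carbon is disfavoured). C2 is set in the intermolecular addition, anti to the C–O bond of the neighbouring (R)-carbinol centre (Felkin–Anh-type), and the C2 epimers are diastereomers removed by chromatography. C1 is set in the ring closure trans to the C2 substituent, and C5 relative to C1 by a chair-like transition state that keeps Bpin on the side of the enolate C–O carbon (future C6) and away from the propyl-bearing C10 (allylic strain). The step needs radical addition β to boron, which the radical-stabilising empty p-orbital of boron secures, and addition faster than hydrogen abstraction from THF, which excess 10 at high concentration should secure.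

Step 7
Reactants: 11 (1S,2R,5R)-spirocyclic boronate
Product: 12 (1S,2R,5S)-hydroxy ketone
Conditions: H2O2 (30 % aq.), NaHCO3, THF/H2O, 0 °C to rt
Reagents that add atoms: hydrogen peroxide, OO
Why: Oxidation of a secondary alkyl boronate by 1,2-migration of carbon from boron to oxygen, with retention at C1; the mild buffer avoids retro-aldol cleavage.

Step 8
Reactants: 12 (1S,2R,5S)-hydroxy ketone
Product: 13 (1S,2R,5S,6S)-diol
Conditions: MeLi, CeCl3, THF, −78 °C
Reagents that add atoms: methyllithium, [Li]C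
Why: 1,2-Addition of a weakly basic organocerium reagent (suppresses retro-aldol cleavage); the C1–O arm, cis to C6 and held pseudo-axial on C5 by allylic strain with the C10 propyl chain, blocks one face, so methyl should enter from the C4 face and set C6 with OH cis to C1.

Step 9
Reactants: 13 (1S,2R,5S,6S)-diol
Product: 14 silylene alkene
Conditions: tBu2Si(OTf)2, 2,6-lutidine, CH2Cl2, 0 °C to rt
Reagents that add atoms: di-tert-butylsilyl bis(trifluoromethanesulfonate), CC(C)(C)[Si](OS(=O)(=O)C(F)(F)F)(OS(=O)(=O)C(F)(F)F)C(C)(C)C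
Why: Silylene formation: the two hydroxyls are syn across the spiro centre and close a six-membered 1,3-dioxa-2-silinane that protects both until step 21.

Step 10
Reactants: 14 silylene alkene
Product: 16 (9S,10S)-silylene alcohol, via alkylborane 15 (not isolated)
Conditions: BH3·THF, THF, 0 °C to rt; then H2O2, aq. NaOH, 0 °C
Reagents that add atoms: hydrogen peroxide, OO
Why: Hydroboration–oxidation: boron adds to the less substituted C9 and hydrogen to C10, syn and from the C4 face (the other face is shielded by the pseudo-axial C1 arm and the silylene ring), which sets C10 with the propyl chain cis to C1.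

Step 11
Reactants: 16 (9S,10S)-silylene alcohol
Product: 17 (10S)-silylene ketone
Conditions: Dess–Martin periodinane, NaHCO3, CH2Cl2, rt
Reagents that add atoms: none
Why: Dess–Martin oxidation of the secondary alcohol under buffered conditions that do not epimerise C10.

Step 12
Reactants: 17 (10S)-silylene ketone
Product: 19 kinetic enol triflate, via potassium enolate 18 (not isolated)
Conditions: KN(SiMe3)2, THF, −78 °C; PhNTf2, −78 °C
Reagents that add atoms: N-phenylbis(trifluoromethanesulfonimide), O=S(=O)(N(c1ccccc1)S(=O)(=O)C(F)(F)F)C(F)(F)F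
Why: Kinetic enolisation at the C8 methylene (C10–H is tertiary and flanked by the spiro centre) and O-triflation; C10 is not epimerised.

Step 13
Reactants: 19 kinetic enol triflate; 20 2-bromo-3,3-diethoxyprop-1-ene
Product: 23 diene acetal, via alkenyllithium 21 (not isolated), via alkenylzinc chloride 22 (not isolated)
Conditions: 20, t-BuLi (2 equiv), Et2O, −78 °C; ZnCl2, THF, −78 to 0 °C; then 19, Pd(PPh3)4 (5 mol %), THF, rt to 50 °C
Reagents that add atoms: none
Why: Negishi coupling of the enol triflate with the alkenylzinc reagent obtained by bromine–lithium exchange and transmetalation; it gives the 2,3-disubstituted 1,3-diene and leaves C10 untouched.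

Step 14
Reactants: 23 diene acetal
Product: 24 (Z)-alkylidene acetal
Conditions: H2 (50 atm), (η6-naphthalene)Cr(CO)3 (20 mol %), acetone, 40 °C
Reagents that add atoms: none
Why: Cr(CO)3-catalysed 1,4-hydrogenation: the diene binds η4 in its s-cis form and H2 is delivered to C8 and to the terminal CH2, so the new tetrasubstituted double bond must carry the new methyl cis to C8 and the acetal carbon cis to C10 (Z, the geometry of the target enal); isolated double bonds are not reduced.

Step 15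
Reactants: 24 (Z)-alkylidene acetal
Product: 25 secondary alcohol
Conditions: DDQ, CH2Cl2/pH 7 phosphate buffer, 0 °C
Reagents that add atoms: none
Why: Oxidative cleavage of the PMB ether (hydride abstraction by DDQ, then hydrolysis); silyl groups and the acetal survive at pH 7.

Step 16
Reactants: 25 secondary alcohol
Product: 26 methyl ketone
Conditions: Dess–Martin periodinane, NaHCO3, CH2Cl2, rt
Reagents that add atoms: none
Why: Dess–Martin oxidation removes the auxiliary carbinol stereocentre under conditions that do not epimerise C2.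

Step 17
Reactants: 26 methyl ketone
Product: 28 vinyl triflate, via potassium enolate 27 (not isolated)
Conditions: KN(SiMe3)2, THF, −78 °C; PhNTf2, −78 °C
Reagents that add atoms: N-phenylbis(trifluoromethanesulfonimide), O=S(=O)(N(c1ccccc1)S(=O)(=O)C(F)(F)F)C(F)(F)F
Why: Kinetic deprotonation at the methyl group (C2–H is tertiary and hindered) and O-triflation gives the 1-substituted vinyl triflate; the β-silyloxy group is not eliminated because the C2 enolate is not formed.

Step 18
Reactants: 29 5-bromo-2-methylpent-2-ene; 30 prop-2-yn-1-ol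
Product: 33 (Z)-3-iodo-2-(4-methylpent-3-en-1-yl)prop-2-en-1-ol, via Grignard reagent 31 (not isolated), via alkenylmagnesium alkoxide 32 (not isolated)
Conditions: 29, Mg, THF; then 30 (0.4 equiv), CuI (10 mol %), Et2O/THF, rt; then I2, −40 to 0 °C
Reagents that add atoms: iodine, II
Why: Copper-catalysed anti-carbomagnesiation of the magnesium alkoxide of 30 (Duboudin–Jousseaume reaction): the alkyl group adds to C2 and magnesium to C3 inside a five-membered chelate, and iodinolysis with retention places iodine cis to CH2OH (Z).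

Step 19
Reactants: 33 (Z)-3-iodo-2-(4-methylpent-3-en-1-yl)prop-2-en-1-ol
Product: 34 (2Z,4E)-dienylstannane
Conditions: (E)-Bu3SnCH=CHSnBu3 (2 equiv), PdCl2(MeCN)2 (5 mol %), DMF, rt
Reagents that add atoms: (E)-1,2-bis(tributylstannyl)ethene, CCCC[Sn](CCCC)(CCCC)/C=C/[Sn](CCCC)(CCCC)CCCC
Why: Stille coupling at one tin terminus of the excess (E)-distannane, with retention of both double-bond geometries.

Step 20
Reactants: 28 vinyl triflate; 34 (2Z,4E)-dienylstannane
Product: 35 protected triene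
Conditions: Pd(PPh3)4 (10 mol %), CuCl, LiCl, DMSO, rt to 45 °C
Reagents that add atoms: none
Why: Copper-assisted Stille coupling joins the C(=CH2) carbon to the (E)-CH=CH unit with retention; the free hydroxyl and the acetal are tolerated.

Step 21
Reactants: 35 protected triene
Product: 36 CNP0249558.1
Conditions: HF (48 % aq.), MeCN, 0 °C to rt
Reagents that add atoms: water, O
Why: Fluoride cleavage of the TBS ether and the silylene, together with hydrolysis of the allylic diethyl acetal, releases the tetraol enal; no stereocentre or double bond is touched.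

## Compound list

1 | cyclohexane-1,3-dione | O=C1CCCC(=O)C1 | starting material
2 | spiro[2.5]octane-4,8-dione | O=C1CCCC(=O)C12CC2 | intermediate
3 | lithium 8-oxospiro[2.5]oct-4-en-4-olate | [Li+].[O-]C1=CCCC(=O)C12CC2 | intermediate
4 | 8-oxospiro[2.5]oct-4-en-4-yl trifluoromethanesulfonate | O=C1CCC=C(OS(=O)(=O)C(F)(F)F)C12CC2 | intermediate
5 | allyl tert-butyldimethylsilyl ether | C=CCO[Si](C)(C)C(C)(C)C | starting material
6 | 9-[3-(TBS-oxy)propyl]-9-borabicyclo[3.3.1]nonane | CC(C)(C)[Si](C)(C)OCCCB1C2CCCC1CCC2 | intermediate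
7 | 8-[3-(TBS-oxy)propyl]spiro[2.5]oct-7-en-4-one | O=C1CCC=C(CCCO[Si](C)(C)C(C)(C)C)C12CC2 | intermediate
8 | (R)-but-3-yn-2-ol | C[C@@H](O)C#C | starting material
9 | 1-{[(2R)-but-3-yn-2-yloxy]methyl}-4-methoxybenzene | C[C@@H](OCc1ccc(OC)cc1)C#C | intermediate
10 | 2-[(1E,3R)-3-(PMB-oxy)but-1-en-1-yl]-4,4,5,5-tetramethyl-1,3,2-dioxaborolane | C[C@@H](OCc1ccc(OC)cc1)/C=C/B1OC(C)(C)C(C)(C)O1 | intermediate
11 | (1S,2R,5R)-1-(Bpin)-2-[(1R)-1-(PMB-oxy)ethyl]-10-[3-(TBS-oxy)propyl]spiro[4.5]dec-9-en-6-one | C[C@@H](OCc1ccc(OC)cc1)[C@@H]1CC[C@]2(C(CCCO[Si](C)(C)C(C)(C)C)=CCCC2=O)[C@H]1B3OC(C)(C)C(C)(C)O3 | intermediate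
12 | (1S,2R,5S)-1-hydroxy-2-[(1R)-1-(PMB-oxy)ethyl]-10-[3-(TBS-oxy)propyl]spiro[4.5]dec-9-en-6-one | C[C@@H](OCc1ccc(OC)cc1)[C@@H]1CC[C@]2(C(CCCO[Si](C)(C)C(C)(C)C)=CCCC2=O)[C@H]1O | intermediate
13 | (1S,2R,5S,6S)-6-methyl-2-[(1R)-1-(PMB-oxy)ethyl]-10-[3-(TBS-oxy)propyl]spiro[4.5]dec-9-ene-1,6-diol | C[C@@H](OCc1ccc(OC)cc1)[C@@H]1CC[C@]2(C(CCCO[Si](C)(C)C(C)(C)C)=CCC[C@]2(C)O)[C@H]1O | intermediate
14 | (1S,2S,5S,6S)-1,6-[(di-tert-butylsilanediyl)dioxy]-6-methyl-2-[(1R)-1-(PMB-oxy)ethyl]-10-[3-(TBS-oxy)propyl]spiro[4.5]dec-9-ene | C[C@@H](OCc1ccc(OC)cc1)[C@@H]1CC[C@]2(C(CCCO[Si](C)(C)C(C)(C)C)=CCC[C@]2(C)O3)[C@H]1O[Si]3(C(C)(C)C)C(C)(C)C | intermediate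
15 | C9-borane adduct of 14 (H at C10 and B at C9 syn, on the C4 face) | C[C@@H](OCc1ccc(OC)cc1)[C@@H]1CC[C@]2([C@H](CCCO[Si](C)(C)C(C)(C)C)[C@@H](B)CC[C@]2(C)O3)[C@H]1O[Si]3(C(C)(C)C)C(C)(C)C | intermediate
16 | (1S,2S,5S,6S,9S,10S)-1,6-[(di-tert-butylsilanediyl)dioxy]-6-methyl-2-[(1R)-1-(PMB-oxy)ethyl]-10-[3-(TBS-oxy)propyl]spiro[4.5]decan-9-ol | C[C@@H](OCc1ccc(OC)cc1)[C@@H]1CC[C@]2([C@H](CCCO[Si](C)(C)C(C)(C)C)[C@@H](O)CC[C@]2(C)O3)[C@H]1O[Si]3(C(C)(C)C)C(C)(C)C | intermediate
17 | (1S,2S,5S,6S,10S)-1,6-[(di-tert-butylsilanediyl)dioxy]-6-methyl-2-[(1R)-1-(PMB-oxy)ethyl]-10-[3-(TBS-oxy)propyl]spiro[4.5]decan-9-one | C[C@@H](OCc1ccc(OC)cc1)[C@@H]1CC[C@]2([C@H](CCCO[Si](C)(C)C(C)(C)C)C(=O)CC[C@]2(C)O3)[C@H]1O[Si]3(C(C)(C)C)C(C)(C)C | intermediate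
18 | potassium C8-enolate of 17 | [K+].C[C@@H](OCc1ccc(OC)cc1)[C@@H]1CC[C@]2([C@H](CCCO[Si](C)(C)C(C)(C)C)C([O-])=CC[C@]2(C)O3)[C@H]1O[Si]3(C(C)(C)C)C(C)(C)C | intermediate
19 | (1S,2S,5S,6S,10S)-1,6-[(di-tert-butylsilanediyl)dioxy]-6-methyl-2-[(1R)-1-(PMB-oxy)ethyl]-10-[3-(TBS-oxy)propyl]spiro[4.5]dec-8-en-9-yl trifluoromethanesulfonate | C[C@@H](OCc1ccc(OC)cc1)[C@@H]1CC[C@]2([C@H](CCCO[Si](C)(C)C(C)(C)C)C(OS(=O)(=O)C(F)(F)F)=CC[C@]2(C)O3)[C@H]1O[Si]3(C(C)(C)C)C(C)(C)C | intermediate
20 | 2-bromo-3,3-diethoxyprop-1-ene | C=C(Br)C(OCC)OCC | starting material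
21 | (3,3-diethoxyprop-1-en-2-yl)lithium | [Li]C(=C)C(OCC)OCC | intermediate
22 | chloro(3,3-diethoxyprop-1-en-2-yl)zinc | Cl[Zn]C(=C)C(OCC)OCC | intermediate
23 | (1S,2S,5S,6S,10R)-9-(3,3-diethoxyprop-1-en-2-yl)-1,6-[(di-tert-butylsilanediyl)dioxy]-6-methyl-2-[(1R)-1-(PMB-oxy)ethyl]-10-[3-(TBS-oxy)propyl]spiro[4.5]dec-8-ene | C[C@@H](OCc1ccc(OC)cc1)[C@@H]1CC[C@]2([C@H](CCCO[Si](C)(C)C(C)(C)C)C(C(=C)C(OCC)OCC)=CC[C@]2(C)O3)[C@H]1O[Si]3(C(C)(C)C)C(C)(C)C | intermediate
24 | (1S,2S,5S,6S,10R)-9-[(2Z)-1,1-diethoxypropan-2-ylidene]-1,6-[(di-tert-butylsilanediyl)dioxy]-6-methyl-2-[(1R)-1-(PMB-oxy)ethyl]-10-[3-(TBS-oxy)propyl]spiro[4.5]decane | C[C@@H](OCc1ccc(OC)cc1)[C@@H]1CC[C@]2([C@H](CCCO[Si](C)(C)C(C)(C)C)/C(=C(/C)C(OCC)OCC)CC[C@]2(C)O3)[C@H]1O[Si]3(C(C)(C)C)C(C)(C)C | intermediate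
25 | (1R)-1-[(1S,2S,5S,6S,10R)-9-[(2Z)-1,1-diethoxypropan-2-ylidene]-1,6-[(di-tert-butylsilanediyl)dioxy]-6-methyl-10-[3-(TBS-oxy)propyl]spiro[4.5]decan-2-yl]ethan-1-ol | C[C@@H](O)[C@@H]1CC[C@]2([C@H](CCCO[Si](C)(C)C(C)(C)C)/C(=C(/C)C(OCC)OCC)CC[C@]2(C)O3)[C@H]1O[Si]3(C(C)(C)C)C(C)(C)C | intermediate
26 | 1-[(1S,2R,5S,6S,10R)-9-[(2Z)-1,1-diethoxypropan-2-ylidene]-1,6-[(di-tert-butylsilanediyl)dioxy]-6-methyl-10-[3-(TBS-oxy)propyl]spiro[4.5]decan-2-yl]ethan-1-one | CC(=O)[C@@H]1CC[C@]2([C@H](CCCO[Si](C)(C)C(C)(C)C)/C(=C(/C)C(OCC)OCC)CC[C@]2(C)O3)[C@H]1O[Si]3(C(C)(C)C)C(C)(C)C | intermediate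
27 | potassium methyl-side enolate of 26 | [K+].C=C([O-])[C@@H]1CC[C@]2([C@H](CCCO[Si](C)(C)C(C)(C)C)/C(=C(/C)C(OCC)OCC)CC[C@]2(C)O3)[C@H]1O[Si]3(C(C)(C)C)C(C)(C)C | intermediate
28 | 1-[(1S,2R,5S,6S,10R)-9-[(2Z)-1,1-diethoxypropan-2-ylidene]-1,6-[(di-tert-butylsilanediyl)dioxy]-6-methyl-10-[3-(TBS-oxy)propyl]spiro[4.5]decan-2-yl]ethenyl trifluoromethanesulfonate | C=C(OS(=O)(=O)C(F)(F)F)[C@@H]1CC[C@]2([C@H](CCCO[Si](C)(C)C(C)(C)C)/C(=C(/C)C(OCC)OCC)CC[C@]2(C)O3)[C@H]1O[Si]3(C(C)(C)C)C(C)(C)C | intermediate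
29 | 5-bromo-2-methylpent-2-ene | CC(C)=CCCBr | starting material
30 | prop-2-yn-1-ol | OCC#C | starting material
31 | (4-methylpent-3-en-1-yl)magnesium bromide | CC(C)=CCC[Mg]Br | intermediate
32 | bromomagnesium (2Z)-3-(bromomagnesio)-2-(4-methylpent-3-en-1-yl)prop-2-en-1-olate | Br[Mg]/C=C(\CO[Mg]Br)CCC=C(C)C | intermediate
33 | (2Z)-3-iodo-2-(4-methylpent-3-en-1-yl)prop-2-en-1-ol | OC/C(=C\I)CCC=C(C)C | intermediate
34 | (2Z,4E)-2-(4-methylpent-3-en-1-yl)-5-(tributylstannyl)penta-2,4-dien-1-ol | OC/C(CCC=C(C)C)=C\C=C\[Sn](CCCC)(CCCC)CCCC | intermediate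
35 | (1S,2S,5S,6S,10R)-9-[(2Z)-1,1-diethoxypropan-2-ylidene]-1,6-[(di-tert-butylsilanediyl)dioxy]-2-[(3E,5Z)-6-(hydroxymethyl)-10-methylundeca-1,3,5,9-tetraen-2-yl]-6-methyl-10-[3-(TBS-oxy)propyl]spiro[4.5]decane | C=C(/C=C/C=C(\CO)CCC=C(C)C)[C@@H]1CC[C@]2([C@H](CCCO[Si](C)(C)C(C)(C)C)/C(=C(/C)C(OCC)OCC)CC[C@]2(C)O3)[C@H]1O[Si]3(C(C)(C)C)C(C)(C)C | intermediate
36 | (2Z)-2-[(1S,2S,5S,6S,10R)-1,6-dihydroxy-2-[(3E,5Z)-6-(hydroxymethyl)-10-methylundeca-1,3,5,9-tetraen-2-yl]-10-(3-hydroxypropyl)-6-methylspiro[4.5]decan-9-ylidene]propanal (CNP0249558.1) | C=C(/C=C/C=C(\CO)CCC=C(C)C)[C@@H]1CC[C@]2([C@H](CCCO)/C(=C(/C)C=O)CC[C@]2(C)O)[C@H]1O | target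

## Step count and risks

Total step count: 21. Longest linear sequence: 17 steps (steps 1–3, 6–17, 20, 21).

Steps most likely to fail:

Step 6 (proposed new method). The primary radical may be quenched (reduction or hydrogen abstraction from THF) before it adds to the hindered β-substituted alkenyl boronate, the rebound onto the fully substituted dienolate carbon may be slow, and face selectivity at C2 may be low. The fallback uses known reaction types, sets out from 7 (with 10) and comes back at 11. Iodide-induced ring opening of the cyclopropyl ketone (Me3SiCl, NaI, MeCN, 0 °C) gives the 2-(2-iodoethyl) trimethylsilyl dienol ether F1, in which the C7=C8 position is preserved. A tin-hydride radical annulation (Bu3SnH by syringe pump, AIBN, benzene, 80 °C, excess 10) then makes the same two bonds in two separate events: Giese addition of the primary radical to the alkenyl boronate, and 5-exo cyclisation of the α-boryl radical onto the silyl enol ether. Hydrogen transfer gives the C6 trimethylsilyl ether F2 (C6 epimers); methanolysis (citric acid, MeOH) gives the C6 carbinol F3, and Dess–Martin oxidation returns 11, purified from diastereomers as in the main route.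

Step 14. The hindered 2,3-disubstituted diene may fail to reach the s-cis η4 geometry on Cr(CO)3, the catalyst may be lost by arene exchange with the PMB ring, or unselective reduction may occur. The fallback sets out from 17 and comes back at 24. Ramirez olefination (CBr4, PPh3, Et3N, toluene, 80 °C) gives the 1,1-dibromoalkene F4. Trans-selective Negishi monomethylation (MeZnCl, Pd(PtBu3)2, THF), at the bromide cis to the C8 methylene and away from the branched C10, gives the bromoalkene F5. Bromine–lithium exchange (t-BuLi, −78 °C) and formylation with DMF, with retention, gives the (Z)-enal F6, and HC(OEt)3, PPTS, EtOH converts it into 24.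

Step 10. Hydroboration may be slow or attack the wrong face of the trisubstituted alkene beside the spiro centre, giving the C10 epimer. The fallback sets out from 13 and comes back at 17. Hydroxyl-directed epoxidation (VO(acac)2, t-BuOOH, CH2Cl2), steered by the homoallylic C6 hydroxyl, gives the epoxy diol F7 with oxygen on the face of the C6–OH. Silylene formation (tBu2Si(OTf)2, 2,6-lutidine) gives the epoxy silylene F8. Meinwald rearrangement (BF3·OEt2, CH2Cl2, −78 °C) ionises the tertiary C10–O bond and shifts hydride from C9 to C10 anti to the leaving oxygen, giving ketone 17 with H at C10 on the C4 face.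

Further compounds

F1 | step 6 | {[2-(2-iodoethyl)-3-[3-(TBS-oxy)propyl]cyclohexa-1,3-dien-1-yl]oxy}trimethylsilane | C[Si](C)(C)OC1=C(CCI)C(CCCO[Si](C)(C)C(C)(C)C)=CCC1
F2 | step 6 | C6 trimethylsilyl ether of the annulated boronate (C6 epimers, other centres as in 11) | C[C@@H](OCc1ccc(OC)cc1)[C@@H]1CC[C@]2(C(CCCO[Si](C)(C)C(C)(C)C)=CCCC2O[Si](C)(C)C)[C@H]1B3OC(C)(C)C(C)(C)O3
F3 | step 6 | C6 carbinol of the annulated boronate (C6 epimers, other centres as in 11) | C[C@@H](OCc1ccc(OC)cc1)[C@@H]1CC[C@]2(C(CCCO[Si](C)(C)C(C)(C)C)=CCCC2O)[C@H]1B3OC(C)(C)C(C)(C)O3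
F4 | step 14 | 9-(dibromomethylidene) analogue of 17 | C[C@@H](OCc1ccc(OC)cc1)[C@@H]1CC[C@]2([C@H](CCCO[Si](C)(C)C(C)(C)C)C(=C(Br)Br)CC[C@]2(C)O3)[C@H]1O[Si]3(C(C)(C)C)C(C)(C)C
F5 | step 14 | 9-[(1Z)-1-bromoethylidene] analogue of 17 (Br cis to C10) | C[C@@H](OCc1ccc(OC)cc1)[C@@H]1CC[C@]2([C@H](CCCO[Si](C)(C)C(C)(C)C)/C(=C(/C)Br)CC[C@]2(C)O3)[C@H]1O[Si]3(C(C)(C)C)C(C)(C)C
F6 | step 14 | (2Z)-enal corresponding to acetal 24 | C[C@@H](OCc1ccc(OC)cc1)[C@@H]1CC[C@]2([C@H](CCCO[Si](C)(C)C(C)(C)C)/C(=C(/C)C=O)CC[C@]2(C)O3)[C@H]1O[Si]3(C(C)(C)C)C(C)(C)C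
F7 | step 10 | 9,10-epoxide of diol 13 (oxygen on the face of the C6 hydroxyl) | C[C@@H](OCc1ccc(OC)cc1)[C@@H]1CC[C@]2([C@]5(CCCO[Si](C)(C)C(C)(C)C)O[C@@H]5CC[C@]2(C)O)[C@H]1O
F8 | step 10 | 1,6-O-(di-tert-butylsilanediyl) derivative of F7 | C[C@@H](OCc1ccc(OC)cc1)[C@@H]1CC[C@]2([C@]5(CCCO[Si](C)(C)C(C)(C)C)O[C@@H]5CC[C@]2(C)O3)[C@H]1O[Si]3(C(C)(C)C)C(C)(C)C
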